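The runs stem from a simulated flask for substances that don't exist; the scatter is artificial.

At late times in this flask, at 80 min, target is what remains of a longer journey, so we follow one molecule of starting material. It waits for dissolved gas and becomes target; target may then fall back, turn into isomer of the product, or meet starting material and form side product.

- north-east: starting material 0.18 M; gas phase 5.7 mM (held); run made earlier
- flask: starting material 0.12 M; gas phase 5.7 mM (held); time 80 min

north-east run (percent of the starting material charged)

| time / min | target / % | starting material / % |
|---|---|---|
| 0.667 | 1.3 | 99.1 |
| 1.33 | 2.7 | 98.5 |
| 2.50 | 4.5 | 95.6 |
| 4.00 | 7.7 | 91.9 |
| 8.00 | 12.5 | 85.7 |

(scatter of a reading: 0.5 percentage points)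

- in percentages every species weighs as the starting material in it: one side product counts as two
- at the start none of the gas is dissolved
- the numbers in the tables scatter with a standard deviation of 0.5 percentage points
- candidate steps: target <-> isomer of the product; starting material + dissolved gas <-> target; starting material + target -> side product; gas phase <-> dissolved gas

- amount of target at 80 min, in percent of the starting material charged
- the change that raises the amount of target at 80 min, in percent of the starting material charged most ("none" if none brings more than 2 percentage points) (blue / green / none)
- amount of target at 80 min, in percent of the starting material charged, after green

- blue: doubling the transfer coefficient of the gas phase, all else as stated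
- green: doubling the saturation concentration of gas phase, all else as stated

We reckon between two extreme flasks. In the first, gas transfer is the rate-limiting step and no target falls back, so the same amount turns each minute at any charge. The north-east run lost 14.3% of its charge by 8.00 min, which gives the supply rate ν, the starting material turned per minute on average over those minutes, 3.22 mM min⁻¹, a reading that carries the scatter. At that rate the flask's charge passes in τ = 37.3 min. In the second extreme gas is plentiful, and starting material and target shuttle to a balance that drains slowly. Because the asked time is twice τ, our estimate of the supply passes the flask's charge well before the asked time, so we place the flask near the second extreme. We therefore expect blue to bring little and green to shift the balance; we commit to no percentage.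

The forecast gives 20% (range 13% to 27%), names green as best, and gives 32% after it (range 22% to 43%), holding that “the dissolved gas stays close to saturation”.

The flask gives 21.5%; the best change is green, worth 3.6 percentage points, while blue brings −0.46 points, and 25.1% stands after green.

    target ⇌ isomer of the product (K = 23.0, k = 0.0180 min⁻¹)
    starting material + dissolved gas ⇌ target (K = 110 M⁻¹, k = 64.0 M⁻¹ min⁻¹)
    starting material + target → side product (k = 0.0300 M⁻¹ min⁻¹)
    gas phase ⇌ dissolved gas, rate k4*(csat - [dissolved gas]) (kL = 0.730 min⁻¹)

By 80 min the flask had lost 74.7 mM of starting material on balance, less than the 258 mM that our estimate ν gives for that time. Target's half-life towards isomer of the product, by that forward step taken alone, is 39 min, shorter than the asked time, and in this flask isomer of the product stands at 33.4% against 21.5% of target. With 0.48 M of starting material, ν over the same time amounts to 53.7% of that neighbouring flask's charge. The computed neighbouring flask has lost 54.1% of its charge and holds 16.2% of target.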